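The tetrahydrofuran is disconnected at C2–C3 and C4–C5. O1 with its two identical aryl-bearing carbons C2 and C5 (aryl groups cis) is a symmetric diaryl carbonyl ylide, and C3–C4 with its trans methyl groups is an E-crotonate unit. A sensitised electron-transfer opening of a trans-2,3-diaryloxirane releases the W-shaped ylide, which adds to a magnesium-chelated (R)-N-crotonoyl oxazolidinone; this single (3+2) cycloaddition forms both C–C bonds, closes the ring and sets all four stereocentres. The precursors are the bis(4-benzyloxy-3,5-dimethoxyphenyl)oxirane from syringaldehyde and the crotonoyl imide. The acyl group is then reduced to the second methyl group and the benzyl ethers are removed.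

Key step: step 5

Remark: the oxirane is made and used as the racemate, since both of its stereocentres are erased in the planar ylide; its SMILES shows one enantiomer. Ring numbering throughout: O1, C2 (aryl), C3 (acyl, later methyl), C4 (methyl), C5 (aryl).

Step 1
Reactants: 1 syringaldehyde (4-hydroxy-3,5-dimethoxybenzaldehyde); 2 benzyl bromide
Product: 3 4-(benzyloxy)-3,5-dimethoxybenzaldehyde
Conditions: BnBr, K2CO3, DMF, 60 °C
Reagents that add atoms: benzyl bromide (compound 2), BrCc1ccccc1
Why: Williamson ether synthesis, in which the phenoxide formed with carbonate displaces bromide from the reactive benzylic halide while the aldehyde is inert; no stereocentre is formed.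

Step 2
Reactants: 3 4-(benzyloxy)-3,5-dimethoxybenzaldehyde (two molecules)
Product: 4 (E)-1,2-bis[4-(benzyloxy)-3,5-dimethoxyphenyl]ethene
Conditions: TiCl4, Zn, pyridine, THF, 0 °C then reflux
Reagents that add atoms: none
Why: McMurry reductive coupling of an aromatic aldehyde on low-valent titanium should give the thermodynamically preferred E-stilbene, with pyridine buffering the Lewis-acidic metal chlorides so that the aryl benzyl ethers survive; no stereocentre is formed.

Step 3
Reactants: 4 (E)-1,2-bis[4-(benzyloxy)-3,5-dimethoxyphenyl]ethene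
Product: 5 rac-trans-2,3-bis[4-(benzyloxy)-3,5-dimethoxyphenyl]oxirane
Conditions: DMDO (acetone solution, 1.2 equiv), CH2Cl2, 0 °C
Reagents that add atoms: dimethyldioxirane, CC1(C)OO1
Why: Concerted oxygen-atom transfer from the dioxirane (Prilezhaev-type epoxidation) is stereospecific, so the E-alkene should give the trans-oxirane as a racemate, and the neutral reagent leaves only acetone, which spares the acid-labile benzylic oxirane.

Step 4
Reactants: 6 (R)-4-benzyloxazolidin-2-one; 7 (E)-crotonyl chloride
Product: 9 (R)-4-benzyl-3-[(E)-but-2-enoyl]oxazolidin-2-one, via lithiated oxazolidinone 8 (not isolated)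
Conditions: n-BuLi, THF, −78 °C; then (E)-crotonyl chloride, −78 to 0 °C
Reagents that add atoms: (E)-crotonyl chloride (compound 7), C/C=C/C(=O)Cl
Why: N-Acylation of the lithium salt of the oxazolidinone by the acid chloride at low temperature is the standard imide synthesis, and it leaves the auxiliary stereocentre and the E-alkene untouched.

Step 5
Reactants: 5 rac-trans-2,3-bis[4-(benzyloxy)-3,5-dimethoxyphenyl]oxirane; 9 (R)-4-benzyl-3-[(E)-but-2-enoyl]oxazolidin-2-one
Product: 11 (R)-4-benzyl-3-{[(2S,3S,4S,5R)-2,5-bis[4-(benzyloxy)-3,5-dimethoxyphenyl]-4-methyltetrahydrofuran-3-yl]carbonyl}oxazolidin-2-one, via W-shaped carbonyl ylide 10 (not isolated)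
Conditions: 9 (1.5 equiv) premixed with Mg(ClO4)2 (1.5 equiv), 4 Å MS, CH2Cl2/MeCN 3:1; 9,10-dicyanoanthracene (5 mol %), biphenyl (0.5 equiv), 405 nm LED, Ar, −20 °C; 5 added slowly
Reagents that add atoms: none
Why: Proposed new method: excited 9,10-dicyanoanthracene (relayed by biphenyl) should oxidise the trialkoxyaryl oxirane, whose radical cation opens at its C–C bond and, after back electron transfer, leaves the planar exo,exo ylide 10, which is trapped by the magnesium-chelated, LUMO-lowered crotonoyl imide in a concerted suprafacial [4π+2π] addition that forms C2–C3 and C4–C5 together. The closest known reaction type is the racemic electron-transfer-sensitised (3+2) cycloaddition of 2,3-diaryloxiranes with electron-poor alkenes; chelated N-enoyl oxazolidinones are established dipolarophiles for other 1,3-dipoles, but the combination is untested. The tetrahydrofuran ring is closed by this intermolecular two-bond cycloaddition itself, with no separate cyclisation event. C2 and C5 should become cis because both aryl groups occupy the outer positions of the W-shaped ylide, C3 and C4 trans because the E-alkene reacts suprafacially, and their absolute configuration follows from the (R)-benzyl group, which in the s-cis two-point chelate covers the Cα-Si face so that the ylide bonds to the Cα-Re face. Alkene facial selectivity is the only selectivity needed, since the symmetric ylide has no regiochemistry and the endo or exo orientation merely decides whether the acyl or the methyl group lies cis to the aryl groups, a difference that disappears when the acyl group becomes methyl; adducts from the wrong face are diastereomers of 11 and can be removed at this stage. Irradiating only the sensitiser, using a non-nucleophilic and non-oxidisable counter-ion, pre-forming the 1:1 chelate and feeding the oxirane slowly at −20 °C are meant to keep acid-type rearrangement of the oxirane behind the cycloaddition.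

Step 6
Reactants: 11 (R)-4-benzyl-3-{[(2S,3S,4S,5R)-2,5-bis[4-(benzyloxy)-3,5-dimethoxyphenyl]-4-methyltetrahydrofuran-3-yl]carbonyl}oxazolidin-2-one
Product: 12 [(2S,3R,4S,5R)-2,5-bis[4-(benzyloxy)-3,5-dimethoxyphenyl]-4-methyltetrahydrofuran-3-yl]methanol
Conditions: LiBH4, H2O (1 equiv), Et2O/THF, 0 °C
Reagents that add atoms: none
Why: Reductive cleavage of the N-acyloxazolidinone with lithium borohydride, in which hydride adds to the more electrophilic exocyclic carbonyl and the released aldehyde is reduced on to the primary alcohol, so no stereocentre changes (C3 becomes R by CIP priority only) and auxiliary 6 is recovered.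

Step 7
Reactants: 12 [(2S,3R,4S,5R)-2,5-bis[4-(benzyloxy)-3,5-dimethoxyphenyl]-4-methyltetrahydrofuran-3-yl]methanol
Product: 13 [(2S,3R,4S,5R)-2,5-bis[4-(benzyloxy)-3,5-dimethoxyphenyl]-4-methyltetrahydrofuran-3-yl]methyl methanesulfonate
Conditions: MsCl, Et3N, CH2Cl2, 0 °C
Reagents that add atoms: methanesulfonyl chloride, CS(=O)(=O)Cl
Why: Mesylation (O-sulfonylation) of the primary alcohol takes place at oxygen only, so the four ring stereocentres are untouched.

Step 8
Reactants: 13 [(2S,3R,4S,5R)-2,5-bis[4-(benzyloxy)-3,5-dimethoxyphenyl]-4-methyltetrahydrofuran-3-yl]methyl methanesulfonate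
Product: 14 (2S,3S,4S,5R)-2,5-bis[4-(benzyloxy)-3,5-dimethoxyphenyl]-3,4-dimethyltetrahydrofuran
Conditions: LiEt3BH, THF, 0 °C to rt
Reagents that add atoms: none
Why: SN2 hydride displacement of the primary sulfonate by the strongly nucleophilic triethylborohydride should turn CH2OMs into CH3 at a non-stereogenic carbon, while the aryl ethers and the ring are inert to hydride (C3 returns to S by CIP priority only).

Step 9
Reactants: 14 (2S,3S,4S,5R)-2,5-bis[4-(benzyloxy)-3,5-dimethoxyphenyl]-3,4-dimethyltetrahydrofuran
Product: 15 4,4'-[(2S,3S,4S,5R)-3,4-dimethyltetrahydrofuran-2,5-diyl]bis(2,6-dimethoxyphenol) (target)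
Conditions: H2 (1 atm), 10% Pd/C, EtOAc, rt
Reagents that add atoms: none
Why: Palladium-catalysed hydrogenolysis cleaves aryl benzyl ethers much faster than the ring benzylic C–O bonds under neutral conditions at 1 atm, so stopping after uptake of two equivalents of hydrogen should leave the ring and its four stereocentres intact.

Compound list
1 | syringaldehyde | COc1cc(C=O)cc(OC)c1O | starting material
2 | benzyl bromide | BrCc1ccccc1 | starting material
3 | 4-(benzyloxy)-3,5-dimethoxybenzaldehyde | COc1cc(C=O)cc(OC)c1OCc1ccccc1 | intermediate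
4 | (E)-1,2-bis[4-(benzyloxy)-3,5-dimethoxyphenyl]ethene | COc1cc(/C=C/c2cc(OC)c(OCc3ccccc3)c(OC)c2)cc(OC)c1OCc1ccccc1 | intermediate
5 | rac-trans-2,3-bis[4-(benzyloxy)-3,5-dimethoxyphenyl]oxirane (racemate; (2S,3S) enantiomer drawn) | COc1cc([C@@H]2O[C@H]2c2cc(OC)c(OCc3ccccc3)c(OC)c2)cc(OC)c1OCc1ccccc1 | intermediate
6 | (R)-4-benzyloxazolidin-2-one | O=C1N[C@H](Cc2ccccc2)CO1 | starting material
7 | (E)-crotonyl chloride | C/C=C/C(=O)Cl | starting material
8 | lithium salt of (R)-4-benzyloxazolidin-2-one (not isolated) | [Li+].O=C1[N-][C@H](Cc2ccccc2)CO1 | intermediate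
9 | (R)-4-benzyl-3-[(E)-but-2-enoyl]oxazolidin-2-one | C/C=C/C(=O)N1[C@H](Cc2ccccc2)COC1=O | intermediate
10 | exo,exo (W-shaped) 1,3-bis[4-(benzyloxy)-3,5-dimethoxyphenyl] carbonyl ylide (not isolated; one resonance form) | COc1cc(/C=[O+]/[CH-]c2cc(OC)c(OCc3ccccc3)c(OC)c2)cc(OC)c1OCc1ccccc1 | intermediate
11 | (R)-4-benzyl-3-{[(2S,3S,4S,5R)-2,5-bis[4-(benzyloxy)-3,5-dimethoxyphenyl]-4-methyltetrahydrofuran-3-yl]carbonyl}oxazolidin-2-one | COc1cc([C@H]2O[C@@H](c3cc(OC)c(OCc4ccccc4)c(OC)c3)[C@@H](C)[C@@H]2C(=O)N2[C@H](Cc3ccccc3)COC2=O)cc(OC)c1OCc1ccccc1 | intermediate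
12 | [(2S,3R,4S,5R)-2,5-bis[4-(benzyloxy)-3,5-dimethoxyphenyl]-4-methyltetrahydrofuran-3-yl]methanol | COc1cc([C@H]2O[C@@H](c3cc(OC)c(OCc4ccccc4)c(OC)c3)[C@@H](C)[C@@H]2CO)cc(OC)c1OCc1ccccc1 | intermediate
13 | [(2S,3R,4S,5R)-2,5-bis[4-(benzyloxy)-3,5-dimethoxyphenyl]-4-methyltetrahydrofuran-3-yl]methyl methanesulfonate | COc1cc([C@H]2O[C@@H](c3cc(OC)c(OCc4ccccc4)c(OC)c3)[C@@H](C)[C@@H]2COS(C)(=O)=O)cc(OC)c1OCc1ccccc1 | intermediate
14 | (2S,3S,4S,5R)-2,5-bis[4-(benzyloxy)-3,5-dimethoxyphenyl]-3,4-dimethyltetrahydrofuran | COc1cc([C@H]2O[C@@H](c3cc(OC)c(OCc4ccccc4)c(OC)c3)[C@@H](C)[C@@H]2C)cc(OC)c1OCc1ccccc1 | intermediate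
15 | 4,4'-[(2S,3S,4S,5R)-3,4-dimethyltetrahydrofuran-2,5-diyl]bis(2,6-dimethoxyphenol) | COc1cc([C@H]2O[C@@H](c3cc(OC)c(O)c(OC)c3)[C@@H](C)[C@@H]2C)cc(OC)c1O | target

Total step count: 9. Longest linear sequence: 8 steps (steps 1, 2, 3, 5, 6, 7, 8, 9); the imide branch is step 4.

Steps most likely to fail

Step 5 (Proposed new method). Lewis-acid-promoted rearrangement of the oxirane may outrun ylide formation, trapping of the ylide by the β-methyl-substituted dipolarophile may be slow, and the facial selectivity of the chelate may be poor. The fallback uses only known chemistry and gives up both the chelating salt and the auxiliary. Setting out from 5, the established salt-free sensitised cycloaddition (9,10-dicyanoanthracene, MeCN, 405 nm) is run with commercial bis[(1R,2S,5R)-menthyl] fumarate, a far more reactive and symmetric dipolarophile. It should give the 2,5-cis-3,4-trans diester as two diastereomers that differ only in the alkene face, because a fumarate has no endo/exo distinction. No induction is relied on; crystallisation or chromatography is to deliver bis[(1R,2S,5R)-menthyl] (2S,3S,4S,5R)-2,5-bis[4-(benzyloxy)-3,5-dimethoxyphenyl]tetrahydrofuran-3,4-dicarboxylate F1, assigned by correlation with 14. LiAlH4 in THF should then give [(2S,3R,4R,5R)-2,5-bis[4-(benzyloxy)-3,5-dimethoxyphenyl]tetrahydrofuran-3,4-diyl]dimethanol F2, and MsCl/Et3N its bis(methanesulfonate) F3. LiEt3BH reduces both sulfonates to methyl groups, which brings the sequence back to the route at 14.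

Step 3. The electron-rich oxirane may rearrange to carbonyl compounds during oxidation or purification, or the trialkoxyarenes may be oxidised in competition. The fallback builds the oxirane under basic conditions and also bypasses step 2. Setting out from 3, NaBH4 in MeOH gives [4-(benzyloxy)-3,5-dimethoxyphenyl]methanol F4. Tetrahydrothiophene and HBF4·OEt2 in CH2Cl2 convert it into 1-[4-(benzyloxy)-3,5-dimethoxybenzyl]tetrahydrothiophenium tetrafluoroborate F5. F5 and a second portion of 3 with KOH in MeCN should give the trans-oxirane by sulfonium-ylide epoxidation (Corey–Chaykovsky type, trans-selective for benzylic ylides), returning to the route at 5.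

Step 6. Hydride may attack the ring carbonyl of the hindered imide and open the auxiliary instead of releasing the alcohol. The fallback separates cleavage from reduction. Setting out from 11, LiOH/H2O2 in THF–H2O at 0 °C (hydroperoxide attacks the exocyclic carbonyl selectively) should give (2S,3S,4S,5R)-2,5-bis[4-(benzyloxy)-3,5-dimethoxyphenyl]-4-methyltetrahydrofuran-3-carboxylic acid F6. BH3·SMe2 in THF then reduces the acid, returning to the route at 12.

Further compounds
F1 | step 5 | bis[(1R,2S,5R)-menthyl] (2S,3S,4S,5R)-2,5-bis[4-(benzyloxy)-3,5-dimethoxyphenyl]tetrahydrofuran-3,4-dicarboxylate | COc1cc([C@H]2O[C@@H](c3cc(OC)c(OCc4ccccc4)c(OC)c3)[C@@H](C(=O)O[C@@H]3C[C@H](C)CC[C@H]3C(C)C)[C@@H]2C(=O)O[C@@H]2C[C@H](C)CC[C@H]2C(C)C)cc(OC)c1OCc1ccccc1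
F2 | step 5 | [(2S,3R,4R,5R)-2,5-bis[4-(benzyloxy)-3,5-dimethoxyphenyl]tetrahydrofuran-3,4-diyl]dimethanol | COc1cc([C@H]2O[C@@H](c3cc(OC)c(OCc4ccccc4)c(OC)c3)[C@@H](CO)[C@@H]2CO)cc(OC)c1OCc1ccccc1
F3 | step 5 | [(2S,3R,4R,5R)-2,5-bis[4-(benzyloxy)-3,5-dimethoxyphenyl]tetrahydrofuran-3,4-diyl]dimethyl bis(methanesulfonate) | COc1cc([C@H]2O[C@@H](c3cc(OC)c(OCc4ccccc4)c(OC)c3)[C@@H](COS(C)(=O)=O)[C@@H]2COS(C)(=O)=O)cc(OC)c1OCc1ccccc1
F4 | step 3 | [4-(benzyloxy)-3,5-dimethoxyphenyl]methanol | COc1cc(CO)cc(OC)c1OCc1ccccc1
F5 | step 3 | 1-[4-(benzyloxy)-3,5-dimethoxybenzyl]tetrahydrothiophenium tetrafluoroborate | COc1cc(C[S+]2CCCC2)cc(OC)c1OCc1ccccc1.F[B-](F)(F)F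
F6 | step 6 | (2S,3S,4S,5R)-2,5-bis[4-(benzyloxy)-3,5-dimethoxyphenyl]-4-methyltetrahydrofuran-3-carboxylic acid | COc1cc([C@H]2O[C@@H](c3cc(OC)c(OCc4ccccc4)c(OC)c3)[C@@H](C)[C@@H]2C(=O)O)cc(OC)c1OCc1ccccc1
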